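**Retrosynthetic overview**
1. 18 ⇐ 17: methanolysis of one aryl pivalate (last step).
2. 17 ⇐ 9 + 15: the C6–C(benzylic) bond and the (R)-diarylmethine centre are made together in one new step, a chiral phosphoric acid-catalysed ortho-alkylation of phenol 9 by the para-quinone methide 16 formed from racemic alcohol 15.
3. 9 ⇐ 8 ⇐ 7 ⇐ 6 ⇐ 5 ⇐ 3 + 4: pyran ring by invertive Mitsunobu closure of an (R)-carbinol from asymmetric transfer hydrogenation; three-carbon chain by Claisen–Schmidt condensation.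
4. 15 ⇐ 14 ⇐ 13 ⇐ 12 ⇐ 10 + 11: Claisen–Schmidt condensation, pivaloylation, hydrogenation, ketone reduction.
5. Ring order: the four benzene rings are bought; the pyran ring (the only ring made) is closed in step 6, before the two halves are joined in step 12.

Assumption: 1, 4, 10, 11 and all reagents are bought; the enantiomer of the acid that leads to the (R)-centre in step 12 is assigned from the first run.

**Route**

Step 1
Reactants: 1 1-(2,5-dihydroxyphenyl)ethanone
Product: 2 1-[5-(benzyloxy)-2-hydroxyphenyl]ethanone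
Conditions: BnBr (1.05 equiv), K2CO3 (1.1 equiv), acetone, reflux
Reagents that add atoms: benzyl bromide BrCc1ccccc1
Why: Williamson ether synthesis in which only the 5-OH reacts, because the 2-OH is held in a hydrogen bond to the ketone.

Step 2
Reactants: 2 1-[5-(benzyloxy)-2-hydroxyphenyl]ethanone
Product: 3 1-[5-(benzyloxy)-2-methoxyphenyl]ethanone
Conditions: MeI (2 equiv), K2CO3 (2 equiv), DMF, 50 °C
Reagents that add atoms: iodomethane CI
Why: Williamson O-methylation of the remaining chelated phenol under more forcing conditions.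

Step 3
Reactants: 3 1-[5-(benzyloxy)-2-methoxyphenyl]ethanone; 4 4-(benzyloxy)-2-hydroxybenzaldehyde
Product: 5 (E)-3-[4-(benzyloxy)-2-hydroxyphenyl]-1-[5-(benzyloxy)-2-methoxyphenyl]prop-2-en-1-one
Conditions: KOH (5 equiv), EtOH/H2O, rt to 50 °C; AcOH to pH 6
Reagents that add atoms: none
Why: Claisen–Schmidt (crossed aldol) condensation, a standard way to 2-hydroxychalcones from salicylaldehydes, giving the E-enone after elimination of water.

Step 4
Reactants: 5 (E)-3-[4-(benzyloxy)-2-hydroxyphenyl]-1-[5-(benzyloxy)-2-methoxyphenyl]prop-2-en-1-one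
Product: 6 3-[4-(benzyloxy)-2-hydroxyphenyl]-1-[5-(benzyloxy)-2-methoxyphenyl]propan-1-one
Conditions: H2 (1 atm), 10% Pd/C, Ph2S (0.01 equiv), EtOAc, rt
Reagents that add atoms: none
Why: Catalytic hydrogenation over sulfide-poisoned palladium on carbon saturates the enone C=C and leaves benzyl ethers and the aryl ketone untouched.

Step 5
Reactants: 6 3-[4-(benzyloxy)-2-hydroxyphenyl]-1-[5-(benzyloxy)-2-methoxyphenyl]propan-1-one
Product: 7 (1R)-1-[5-(benzyloxy)-2-methoxyphenyl]-3-[4-(benzyloxy)-2-hydroxyphenyl]propan-1-ol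
Conditions: RuCl(p-cymene)[(R,R)-TsNCH(Ph)CH(Ph)NH2] (1 mol %), HCO2H/Et3N (5:2), EtOAc, 30 °C
Reagents that add atoms: none
Why: Noyori–Ikariya asymmetric transfer hydrogenation of an aryl alkyl ketone, in which the (R,R)-catalyst gives the (R)-carbinol as it does with acetophenone and the free phenol is tolerated.

Step 6
Reactants: 7 (1R)-1-[5-(benzyloxy)-2-methoxyphenyl]-3-[4-(benzyloxy)-2-hydroxyphenyl]propan-1-ol
Product: 8 (2S)-7-(benzyloxy)-2-[5-(benzyloxy)-2-methoxyphenyl]-3,4-dihydro-2H-chromene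
Conditions: PPh3 (1.3 equiv), DIAD (1.3 equiv), toluene, 0 °C, 0.02 M
Reagents that add atoms: none
Why: Intramolecular Mitsunobu etherification, in which the only free phenol displaces the activated benzylic alcohol by SN2 and so inverts (R) to the (2S)-chroman centre.

Step 7
Reactants: 8 (2S)-7-(benzyloxy)-2-[5-(benzyloxy)-2-methoxyphenyl]-3,4-dihydro-2H-chromene
Product: 9 (2S)-2-(5-hydroxy-2-methoxyphenyl)-3,4-dihydro-2H-chromen-7-ol
Conditions: H2 (1 atm), 10% Pd/C, EtOAc/MeOH, rt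
Reagents that add atoms: none
Why: Hydrogenolysis of the two primary benzyl ethers, while the hindered secondary cyclic C2–O bond is far slower under neutral conditions and the C2 centre is not touched.

Step 8
Reactants: 10 1-[4-(benzyloxy)phenyl]ethanone; 11 4-hydroxy-2-methoxybenzaldehyde
Product: 12 (E)-1-[4-(benzyloxy)phenyl]-3-(4-hydroxy-2-methoxyphenyl)prop-2-en-1-one
Conditions: HCl (g, sat.), EtOH, 0 °C to rt; aq NaOAc
Reagents that add atoms: none
Why: Acid-catalysed Claisen–Schmidt condensation, chosen because under base the aldehyde would sit as an unreactive phenoxide, giving the thermodynamic E-enone.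

Step 9
Reactants: 12 (E)-1-[4-(benzyloxy)phenyl]-3-(4-hydroxy-2-methoxyphenyl)prop-2-en-1-one
Product: 13 4-{(E)-3-[4-(benzyloxy)phenyl]-3-oxoprop-1-en-1-yl}-3-methoxyphenyl pivalate
Conditions: PivCl (1.2 equiv), Et3N (1.5 equiv), DMAP (5 mol %), CH2Cl2, 0 °C to rt
Reagents that add atoms: pivaloyl chloride CC(C)(C)C(=O)Cl
Why: DMAP-catalysed O-acylation, which turns the resorcinol-type ring into a poor nucleophile for step 12.

Step 10
Reactants: 13 4-{(E)-3-[4-(benzyloxy)phenyl]-3-oxoprop-1-en-1-yl}-3-methoxyphenyl pivalate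
Product: 14 4-[3-(4-hydroxyphenyl)-3-oxopropyl]-3-methoxyphenyl pivalate
Conditions: H2 (1 atm), 10% Pd/C, EtOAc/EtOH, rt
Reagents that add atoms: none
Why: One catalytic hydrogenation saturates the enone C=C and hydrogenolyses the benzyl ether, while the para-hydroxyaryl ketone and the pivalate stay.

Step 11
Reactants: 14 4-[3-(4-hydroxyphenyl)-3-oxopropyl]-3-methoxyphenyl pivalate
Product: 15 rac-4-[3-hydroxy-3-(4-hydroxyphenyl)propyl]-3-methoxyphenyl pivalate
Conditions: NaBH4 (2 equiv), CeCl3·7H2O (1 equiv), MeOH/THF, 0 °C; pH 7 phosphate buffer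
Reagents that add atoms: none
Why: Luche-type borohydride reduction, fast and only weakly basic so the aryl pivalate survives; the racemic carbinol is acceptable because this centre becomes planar in step 12.

Step 12
Reactants: 9 (2S)-2-(5-hydroxy-2-methoxyphenyl)-3,4-dihydro-2H-chromen-7-ol; 15 rac-4-[3-hydroxy-3-(4-hydroxyphenyl)propyl]-3-methoxyphenyl pivalate
Product: 17 4-{(3R)-3-[(2S)-7-hydroxy-2-(5-hydroxy-2-methoxyphenyl)-3,4-dihydro-2H-chromen-6-yl]-3-(4-hydroxyphenyl)propyl}-3-methoxyphenyl pivalate, via para-quinone methide 16 (not isolated)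
Conditions: 3,3'-bis(2,4,6-triisopropylphenyl)-1,1'-binaphthyl-2,2'-diyl hydrogen phosphate (10 mol %, enantiomer giving 17), 4 Å MS, CH2Cl2/PhCF3 (1:1), 0 °C to rt; 15 added over 6 h to 9 (1.5 equiv)
Reagents that add atoms: none
Why: Proposed new method: a stereoconvergent, chiral phosphoric acid-catalysed ortho-C–H alkylation of a free resorcinol-type phenol by an enolisable δ-alkyl para-quinone methide without blocking groups, in which the acid dehydrates racemic 15 to planar 16, binds the carbonyl oxygen of 16 through P–OH and the 7-OH of 9 through P=O, and so directs C6 (ortho to 7-OH, para to O1, less hindered than C8) to one face of the exocyclic carbon in a 1,6-addition that sets the (R)-centre under catalyst control, the pivalate ring and the singly activated 2-aryl ring being too weak as nucleophiles to compete; the closest known reaction type is the chiral phosphoric acid-catalysed 1,6-addition (Friedel–Crafts) of naphthols and indoles to δ-aryl para-quinone methides generated in situ from para-hydroxybenzyl alcohols.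

Step 13
Reactants: 17 4-{(3R)-3-[(2S)-7-hydroxy-2-(5-hydroxy-2-methoxyphenyl)-3,4-dihydro-2H-chromen-6-yl]-3-(4-hydroxyphenyl)propyl}-3-methoxyphenyl pivalate
Product: 18 (2S)-2-(5-hydroxy-2-methoxyphenyl)-6-[(1R)-3-(4-hydroxy-2-methoxyphenyl)-1-(4-hydroxyphenyl)propyl]-3,4-dihydro-2H-chromen-7-ol
Conditions: K2CO3 (3 equiv), degassed MeOH, rt; aq NH4Cl
Reagents that add atoms: none
Why: Base-mediated transesterification (methanolysis) of the aryl pivalate, which touches neither stereocentre nor the methyl ethers.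

**Compound list**
1 | 1-(2,5-dihydroxyphenyl)ethanone | CC(=O)c1cc(O)ccc1O | starting material
2 | 1-[5-(benzyloxy)-2-hydroxyphenyl]ethanone | CC(=O)c1cc(OCc2ccccc2)ccc1O | intermediate
3 | 1-[5-(benzyloxy)-2-methoxyphenyl]ethanone | COc1ccc(OCc2ccccc2)cc1C(C)=O | intermediate
4 | 4-(benzyloxy)-2-hydroxybenzaldehyde | O=Cc1ccc(OCc2ccccc2)cc1O | starting material
5 | (E)-3-[4-(benzyloxy)-2-hydroxyphenyl]-1-[5-(benzyloxy)-2-methoxyphenyl]prop-2-en-1-one | COc1ccc(OCc2ccccc2)cc1C(=O)/C=C/c1ccc(OCc2ccccc2)cc1O | intermediate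
6 | 3-[4-(benzyloxy)-2-hydroxyphenyl]-1-[5-(benzyloxy)-2-methoxyphenyl]propan-1-one | COc1ccc(OCc2ccccc2)cc1C(=O)CCc1ccc(OCc2ccccc2)cc1O | intermediate
7 | (1R)-1-[5-(benzyloxy)-2-methoxyphenyl]-3-[4-(benzyloxy)-2-hydroxyphenyl]propan-1-ol | COc1ccc(OCc2ccccc2)cc1[C@H](O)CCc1ccc(OCc2ccccc2)cc1O | intermediate
8 | (2S)-7-(benzyloxy)-2-[5-(benzyloxy)-2-methoxyphenyl]-3,4-dihydro-2H-chromene | COc1ccc(OCc2ccccc2)cc1[C@@H]1CCc2ccc(OCc3ccccc3)cc2O1 | intermediate
9 | (2S)-2-(5-hydroxy-2-methoxyphenyl)-3,4-dihydro-2H-chromen-7-ol | COc1ccc(O)cc1[C@@H]1CCc2ccc(O)cc2O1 | intermediate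
10 | 1-[4-(benzyloxy)phenyl]ethanone | CC(=O)c1ccc(OCc2ccccc2)cc1 | starting material
11 | 4-hydroxy-2-methoxybenzaldehyde | COc1cc(O)ccc1C=O | starting material
12 | (E)-1-[4-(benzyloxy)phenyl]-3-(4-hydroxy-2-methoxyphenyl)prop-2-en-1-one | COc1cc(O)ccc1/C=C/C(=O)c1ccc(OCc2ccccc2)cc1 | intermediate
13 | 4-{(E)-3-[4-(benzyloxy)phenyl]-3-oxoprop-1-en-1-yl}-3-methoxyphenyl pivalate | COc1cc(OC(=O)C(C)(C)C)ccc1/C=C/C(=O)c1ccc(OCc2ccccc2)cc1 | intermediate
14 | 4-[3-(4-hydroxyphenyl)-3-oxopropyl]-3-methoxyphenyl pivalate | COc1cc(OC(=O)C(C)(C)C)ccc1CCC(=O)c1ccc(O)cc1 | intermediate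
15 | rac-4-[3-hydroxy-3-(4-hydroxyphenyl)propyl]-3-methoxyphenyl pivalate | COc1cc(OC(=O)C(C)(C)C)ccc1CCC(O)c1ccc(O)cc1 | intermediate
16 | 3-methoxy-4-[3-(4-oxocyclohexa-2,5-dien-1-ylidene)propyl]phenyl pivalate (para-quinone methide) | COc1cc(OC(=O)C(C)(C)C)ccc1CCC=C1C=CC(=O)C=C1 | intermediate (not isolated)
17 | 4-{(3R)-3-[(2S)-7-hydroxy-2-(5-hydroxy-2-methoxyphenyl)-3,4-dihydro-2H-chromen-6-yl]-3-(4-hydroxyphenyl)propyl}-3-methoxyphenyl pivalate | COc1cc(OC(=O)C(C)(C)C)ccc1CC[C@H](c1ccc(O)cc1)c1cc2c(cc1O)O[C@H](c1cc(O)ccc1OC)CC2 | intermediate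
18 | (2S)-2-(5-hydroxy-2-methoxyphenyl)-6-[(1R)-3-(4-hydroxy-2-methoxyphenyl)-1-(4-hydroxyphenyl)propyl]-3,4-dihydro-2H-chromen-7-ol | COc1cc(O)ccc1CC[C@H](c1ccc(O)cc1)c1cc2c(cc1O)O[C@H](c1cc(O)ccc1OC)CC2 | target

**Step count**
Total steps: 13. Longest linear sequence: 9 (steps 1–7, 12, 13). The second branch (steps 8–11) joins at step 12.

**Three steps most likely to fail**

Step 12 (the new union). The risks are:
- low enantioselectivity, because the para-quinone methide terminus carries only H and a flexible alkyl chain;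
- alkylation at C8 or double alkylation;
- loss of 15 by elimination to the conjugated styrene or by self-condensation;
- the unproven sense of induction.

A more acidic N-triflyl phosphoramide analogue of the catalyst, as the appropriate enantiomer, is the first adjustment. The minor (2S,1'S) diastereomer is separable from 17 because the two are diastereomers.

The fallback uses known chemistry only, sets out from 8 and comes back to the route at 18. Vilsmeier–Haack formylation of 8 (POCl3, DMF, 60 °C; aq NaOAc) at C6 gives (2S)-7-(benzyloxy)-2-[5-(benzyloxy)-2-methoxyphenyl]-3,4-dihydro-2H-chromene-6-carbaldehyde F1. Claisen–Schmidt condensation of F1 with purchased 1-[4-(benzyloxy)-2-methoxyphenyl]ethanone (KOH, EtOH/THF, rt) gives (E)-1-[4-(benzyloxy)-2-methoxyphenyl]-3-{(2S)-7-(benzyloxy)-2-[5-(benzyloxy)-2-methoxyphenyl]-3,4-dihydro-2H-chromen-6-yl}prop-2-en-1-one F2. Hayashi–Miyaura asymmetric 1,4-addition of 4-(benzyloxy)phenylboronic acid to F2 gives (3R)-1-[4-(benzyloxy)-2-methoxyphenyl]-3-[4-(benzyloxy)phenyl]-3-{(2S)-7-(benzyloxy)-2-[5-(benzyloxy)-2-methoxyphenyl]-3,4-dihydro-2H-chromen-6-yl}propan-1-one F3. The conditions are [RhCl(C2H4)2]2 (2.5 mol %), 2,5-diphenylbicyclo[2.2.2]octa-2,5-diene (5.5 mol %) in the enantiomeric form that the established facial model assigns to the (R)-centre, KOH, dioxane/H2O, 50 °C. NaBH4 (MeOH/THF, 0 °C) gives (3R)-1-[4-(benzyloxy)-2-methoxyphenyl]-3-[4-(benzyloxy)phenyl]-3-{(2S)-7-(benzyloxy)-2-[5-(benzyloxy)-2-methoxyphenyl]-3,4-dihydro-2H-chromen-6-yl}propan-1-ol F4 as a mixture of carbinol epimers, which does not matter. H2 (1 atm), 10% Pd/C, EtOAc/AcOH (20:1) then removes the electron-rich benzylic hydroxyl and all four benzyl ethers in one operation and delivers 18.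

Step 6 (Mitsunobu closure). The carbinol is an ortho-methoxybenzylic alcohol, so partial ionisation of the activated alcohol could erode the ee. Low temperature and toluene are chosen to suppress this.

The fallback forms the aryl C–O bond instead, with retention, sets out from 3 and comes back at 8. Claisen–Schmidt condensation of 3 with purchased 4-(benzyloxy)-2-bromobenzaldehyde (KOH, EtOH) gives (E)-3-[4-(benzyloxy)-2-bromophenyl]-1-[5-(benzyloxy)-2-methoxyphenyl]prop-2-en-1-one F5. Copper hydride conjugate reduction (Cu(OAc)2·H2O 5 mol %, 1,2-bis(diphenylphosphino)benzene, polymethylhydrosiloxane, t-BuOH, toluene, rt), which spares the aryl bromide, gives 3-[4-(benzyloxy)-2-bromophenyl]-1-[5-(benzyloxy)-2-methoxyphenyl]propan-1-one F6. Corey–Bakshi–Shibata reduction with (R)-1-methyl-3,3-diphenyltetrahydro-1H,3H-pyrrolo[1,2-c][1,3,2]oxazaborole and BH3·SMe2 (THF, −20 °C) gives (1S)-3-[4-(benzyloxy)-2-bromophenyl]-1-[5-(benzyloxy)-2-methoxyphenyl]propan-1-ol F7. Palladium-catalysed intramolecular C–O coupling (Pd(OAc)2, 2-(di-tert-butylphosphino)-1,1'-binaphthyl, Cs2CO3, toluene, 80 °C) closes the pyran ring without touching the carbinol C–O bond, so the (S)-alcohol gives 8.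

Step 8 (acid-catalysed condensation with a free para-hydroxybenzaldehyde). The electron-rich aldehyde and product may give low conversion or HCl/EtOH adducts.

The fallback replaces the aldol by a Wittig olefination under neutral conditions, sets out from 10 and 11 and comes back at 13. Acylation of 11 (PivCl, Et3N, CH2Cl2) gives 4-formyl-3-methoxyphenyl pivalate F8. α-Bromination of 10 (CuBr2, EtOAc/CHCl3, reflux) gives 2-bromo-1-[4-(benzyloxy)phenyl]ethanone F9. PPh3 in toluene gives {2-[4-(benzyloxy)phenyl]-2-oxoethyl}triphenylphosphonium bromide F10. Aqueous Na2CO3 gives the stabilised ylide 1-[4-(benzyloxy)phenyl]-2-(triphenyl-λ5-phosphanylidene)ethanone F11. F8 and F11 in toluene at 100 °C give the E-enone 13 directly, so step 9 is skipped.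

**Further compounds**
F1 | step 12 | (2S)-7-(benzyloxy)-2-[5-(benzyloxy)-2-methoxyphenyl]-3,4-dihydro-2H-chromene-6-carbaldehyde | O=Cc1cc2c(cc1OCc1ccccc1)O[C@H](c1cc(OCc3ccccc3)ccc1OC)CC2
F2 | step 12 | (E)-1-[4-(benzyloxy)-2-methoxyphenyl]-3-{(2S)-7-(benzyloxy)-2-[5-(benzyloxy)-2-methoxyphenyl]-3,4-dihydro-2H-chromen-6-yl}prop-2-en-1-one | COc1cc(OCc2ccccc2)ccc1C(=O)/C=C/c1cc2c(cc1OCc1ccccc1)O[C@H](c1cc(OCc3ccccc3)ccc1OC)CC2
F3 | step 12 | (3R)-1-[4-(benzyloxy)-2-methoxyphenyl]-3-[4-(benzyloxy)phenyl]-3-{(2S)-7-(benzyloxy)-2-[5-(benzyloxy)-2-methoxyphenyl]-3,4-dihydro-2H-chromen-6-yl}propan-1-one | COc1cc(OCc2ccccc2)ccc1C(=O)C[C@H](c1ccc(OCc2ccccc2)cc1)c1cc2c(cc1OCc1ccccc1)O[C@H](c1cc(OCc3ccccc3)ccc1OC)CC2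
F4 | step 12 | (3R)-1-[4-(benzyloxy)-2-methoxyphenyl]-3-[4-(benzyloxy)phenyl]-3-{(2S)-7-(benzyloxy)-2-[5-(benzyloxy)-2-methoxyphenyl]-3,4-dihydro-2H-chromen-6-yl}propan-1-ol (both C1 epimers) | COc1cc(OCc2ccccc2)ccc1C(O)C[C@H](c1ccc(OCc2ccccc2)cc1)c1cc2c(cc1OCc1ccccc1)O[C@H](c1cc(OCc3ccccc3)ccc1OC)CC2
F5 | step 6 | (E)-3-[4-(benzyloxy)-2-bromophenyl]-1-[5-(benzyloxy)-2-methoxyphenyl]prop-2-en-1-one | COc1ccc(OCc2ccccc2)cc1C(=O)/C=C/c1ccc(OCc2ccccc2)cc1Br
F6 | step 6 | 3-[4-(benzyloxy)-2-bromophenyl]-1-[5-(benzyloxy)-2-methoxyphenyl]propan-1-one | COc1ccc(OCc2ccccc2)cc1C(=O)CCc1ccc(OCc2ccccc2)cc1Br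
F7 | step 6 | (1S)-3-[4-(benzyloxy)-2-bromophenyl]-1-[5-(benzyloxy)-2-methoxyphenyl]propan-1-ol | COc1ccc(OCc2ccccc2)cc1[C@@H](O)CCc1ccc(OCc2ccccc2)cc1Br
F8 | step 8 | 4-formyl-3-methoxyphenyl pivalate | COc1cc(OC(=O)C(C)(C)C)ccc1C=O
F9 | step 8 | 2-bromo-1-[4-(benzyloxy)phenyl]ethanone | O=C(CBr)c1ccc(OCc2ccccc2)cc1
F10 | step 8 | {2-[4-(benzyloxy)phenyl]-2-oxoethyl}triphenylphosphonium bromide | O=C(C[P+](c1ccccc1)(c1ccccc1)c1ccccc1)c1ccc(OCc2ccccc2)cc1.[Br-]
F11 | step 8 | 1-[4-(benzyloxy)phenyl]-2-(triphenyl-λ5-phosphanylidene)ethanone | O=C(C=P(c1ccccc1)(c1ccccc1)c1ccccc1)c1ccc(OCc2ccccc2)cc1
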